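**Plan**

- Retrosynthetic cuts, in order: the Si–O bond at C5; the two C–H bonds across C13–C7'; the pyran bonds C7'–C1' and C8–O (syncarpic acid plus a C8 tertiary propargylic alcohol); C8–C13 (4-methylpent-1-yne plus a C8 ketone); the ketone then goes back to (−)-caryophyllene oxide.
- Enabling feature: the pyran array O–C8(spiro)–C13–C7'–C1' joins a 1,3-dione dinucleophile (C1' and the enol oxygen of the syncarpic ring) to a three-carbon dielectrophile C8–C13–C7'. Because C8 is a fully substituted, oxygen-bearing carbon of the nine-membered ring, a tertiary propargylic alcohol supplies that dielectrophile.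
- Forward order: the cyclobutane and the nine-membered ring are bought with the terpene. The epoxide is turned into the (Z)-allylic alcohol, C5 is inverted through the enone, the exocyclic methylene is cut to the C8 ketone and the alkyne is added. The spiro pyran is then closed onto syncarpic acid, its C13=C7' bond is reduced and the silyl group is removed.
- Stereochemistry: C1 and C9 come from caryophyllene oxide; (3Z) from the syn-elimination; C5 (S) from a reagent-controlled Corey–Bakshi–Shibata reduction; C8 from the face-selective, reversible oxa-6π closure; C7' from hydride delivery anti to the C9 branch.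
- Numbering: caryophyllane numbers are used (C1/C9 ring fusion, C11 the gem-dimethyl carbon, C12 the methyl on C4, C13 the carbon on C8). Primed numbers denote the syncarpic ring (C1' its nucleophilic carbon, C2' the enol-ether carbon), and C7' is the isobutyl-bearing carbon.

Key step: step 7

Assumption: syncarpic acid is taken as a purchased material. The carbinol centre made in step 6 is drawn as one epimer only, because C8 becomes planar in step 7 and either epimer should serve.

**Step 1**
Reactants: 1 (−)-caryophyllene oxide
Product: 2 (1R,3Z,5R,9S)-caryophylla-3,8(13)-dien-5-ol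
Conditions: Et2Al(TMP) (TMP = 2,2,6,6-tetramethylpiperidide; from 2,2,6,6-tetramethylpiperidine, n-BuLi and Et2AlCl), toluene, 0 °C → rt; ice-cold 1 M HCl work-up
Reagents that add atoms: none
Why: Base-promoted epoxide-to-allylic-alcohol isomerisation by syn-elimination through an aluminium-bound cyclic transition state, in which the bulky amide should take the C3 hydrogen syn to oxygen (the ring methylene cis to the epoxide hydrogen) instead of a methyl hydrogen, the untouched C5–O bond keeps 5R, and rotation of C2 toward C5 releases the strain of the trans-cyclononene and gives the (3Z) alkene.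

**Step 2**
Reactants: 2 (1R,3Z,5R,9S)-caryophylla-3,8(13)-dien-5-ol
Product: 3 (1R,3Z,9S)-caryophylla-3,8(13)-dien-5-one
Conditions: Dess–Martin periodinane, CH2Cl2, 0 °C → rt
Reagents that add atoms: none
Why: Dess–Martin oxidation of a secondary allylic alcohol is near-neutral and should leave both alkenes and the (Z) geometry untouched, while the C5 centre is erased on purpose so that it can be reset in step 3.

**Step 3**
Reactants: 3 (1R,3Z,9S)-caryophylla-3,8(13)-dien-5-one
Product: 4 (1R,3Z,5S,9S)-caryophylla-3,8(13)-dien-5-ol
Conditions: (R)-1-methyl-3,3-diphenyltetrahydro-1H,3H-pyrrolo[1,2-c][1,3,2]oxazaborole (20 mol%), catecholborane, toluene, −78 °C; then MeOH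
Reagents that add atoms: none
Why: Corey–Bakshi–Shibata 1,2-reduction in which the (R)-oxazaborolidine treats the α-methyl alkenyl arm (C4) as the large group and the C6 methylene as the small one, so that hydride should arrive on the face giving the (5S)-alcohol, while catecholborane does not hydroborate the exocyclic alkene at this temperature.

**Step 4**
Reactants: 4 (1R,3Z,5S,9S)-caryophylla-3,8(13)-dien-5-ol
Product: 5 (1R,3Z,5S,9S)-5-(triisopropylsilyloxy)caryophylla-3,8(13)-diene
Conditions: TIPSOTf, 2,6-lutidine, CH2Cl2, 0 °C
Reagents that add atoms: triisopropylsilyl trifluoromethanesulfonate, CC(C)[Si](C(C)C)(C(C)C)OS(=O)(=O)C(F)(F)F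
Why: Standard silylation of a hindered secondary alcohol with a silyl triflate; the triisopropylsilyl group is chosen because it should withstand the acid of steps 7 and 8 and because its bulk screens the neighbouring C3=C4 bond in step 5.

**Step 5**
Reactants: 5 (1R,3Z,5S,9S)-5-(triisopropylsilyloxy)caryophylla-3,8(13)-diene
Product: 7 (1R,3Z,5S,9S)-5-(triisopropylsilyloxy)-13-norcaryophyll-3-en-8-one, via vicinal diol 6 (not isolated)
Conditions: K2OsO4·2H2O (2 mol%), NaIO4, 2,6-lutidine, 1,4-dioxane/H2O (3:1), rt
Reagents that add atoms: osmium tetroxide (formed from K2OsO4·2H2O and NaIO4), O=[Os](=O)(=O)=O; sodium periodate, [Na+].[O-]I(=O)(=O)=O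
Why: Lemieux–Johnson cleavage in which osmylation should prefer the unhindered 1,1-disubstituted C8=C13 bond over the trisubstituted ring alkene, which is deactivated inductively by its allylic oxygen and shielded by the silyl group; periodate then cuts diol 6 to the ketone, whose trans ring fusion at C9 is the stable one.

**Step 6**
Reactants: 7 (1R,3Z,5S,9S)-5-(triisopropylsilyloxy)-13-norcaryophyll-3-en-8-one; 8 4-methylpent-1-yne
Product: 11 (1R,3Z,5S,8R,9S)-8-(4-methylpent-1-yn-1-yl)-5-(triisopropylsilyloxy)-13-norcaryophyll-3-en-8-ol, via lithium acetylide 9 (not isolated), via cerium acetylide 10 (not isolated)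
Conditions: 8, n-BuLi, THF, −78 °C; anhydrous CeCl3, −78 °C; then 7, −78 → −40 °C; aqueous NH4Cl
Reagents that add atoms: none
Why: 1,2-Addition of an alkynylcerium reagent to a hindered, enolisable ketone, the weakly basic cerium reagent suppressing enolisation; the new C8 centre is drawn as 8R but its configuration is immaterial because C8 is ionised in step 7.

**Step 7**
Reactants: 11 (1R,3Z,5S,8R,9S)-8-(4-methylpent-1-yn-1-yl)-5-(triisopropylsilyloxy)-13-norcaryophyll-3-en-8-ol; 12 syncarpic acid
Product: 16 C5 triisopropylsilyl ether of the spiro 2H-pyran (8R; C13=C7' double bond), via propargylic cation 13 (not isolated), via allenyl trione 14 (not isolated), via 1-oxatriene 15 (not isolated)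
Conditions: 12 (2 equiv), p-TsOH·H2O (10 mol%), MgSO4, ClCH2CH2Cl, 50 °C
Reagents that add atoms: none
Why: Acid ionises the tertiary C8–OH to the alkynyl-stabilised cation 13, the enol carbon C1' of 12 attacks the remote alkyne terminus C7' to give allene 14, and shift of the acidic C1' proton to the central allene carbon C13 gives 1-oxatriene 15, which closes thermally to the pyran by forming C8–O. The closest known reaction type is the acid-catalysed propargylation–allenylation and cycloisomerisation of tertiary propargylic alcohols with cyclic 1,3-diketones to fused 2H-pyrans. The six-membered ring closes by disrotatory oxa-6π electrocyclisation, which only requires a carbonyl cis to the C13=C8 vinyl group on the C1'=C7' bond, and the two carbonyls flanking C1' are equivalent. The new stereocentre C8 is fixed by the face of the C13=C8 terminus that oxygen reaches; the folded nine-membered ring with its trans-fused cyclobutane differentiates the two faces, and because the closure is reversible the spiro centre should settle in the more stable arrangement drawn. The step needs attack at C7' instead of C8, carbon instead of oxygen attack and ionisation at C8 instead of C5: the congested C8 terminus disfavours direct propargylation, any O-alkylation at C8 should funnel into the same allene by propargyl Claisen rearrangement, 12 has a single nucleophilic carbon and cannot aromatise, and the secondary allylic C5–O bond carries an acid-stable silyl ether whereas the C8 cation is tertiary and alkynyl-stabilised.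

**Step 8**
Reactants: 16 C5 triisopropylsilyl ether of the spiro 2H-pyran (8R; C13=C7' double bond)
Product: 18 O-triisopropylsilyl tomentodione P (8S;7'S), via oxocarbenium ion 17 (not isolated)
Conditions: Et3SiH, CF3CO2H, CH2Cl2, −20 → 0 °C
Reagents that add atoms: none
Why: Ionic hydrogenation of the kind used to turn 2H-chromenes into chromans: protonation at C13 of the dienyl ether gives the ring-oxygen-stabilised cation 17, and Et3SiH should deliver hydride to C7' on the face anti to the bulkier C9 branch of the spiro centre (axial attack on the half-chair), which places the isobutyl group cis to C9 (7'S) and keeps the C1'=C2' enol ether in conjugation with the C6' carbonyl.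

**Step 9**
Reactants: 18 O-triisopropylsilyl tomentodione P (8S;7'S)
Product: 19 tomentodione P
Conditions: Bu4NF, THF, 0 °C → rt; aqueous NH4Cl
Reagents that add atoms: none
Why: Fluoride cleaves the silyl ether at the Si–O bond, so the C5 configuration, the enol ether and the non-enolisable triketone array should remain untouched.

**Compound list**

1 | (−)-caryophyllene oxide, (1R,4R,5R,9S)-4,5-epoxycaryophyll-8(13)-ene | C[C@@]12CC[C@@H]3[C@H](CC3(C)C)C(=C)CC[C@H]1O2 | starting material
2 | (1R,3Z,5R,9S)-caryophylla-3,8(13)-dien-5-ol | C/C1=C/C[C@@H]2[C@H](CC2(C)C)C(=C)CC[C@H]1O | intermediate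
3 | (1R,3Z,9S)-caryophylla-3,8(13)-dien-5-one | C/C1=C/C[C@@H]2[C@H](CC2(C)C)C(=C)CCC1=O | intermediate
4 | (1R,3Z,5S,9S)-caryophylla-3,8(13)-dien-5-ol | C/C1=C/C[C@@H]2[C@H](CC2(C)C)C(=C)CC[C@@H]1O | intermediate
5 | (1R,3Z,5S,9S)-5-(triisopropylsilyloxy)caryophylla-3,8(13)-diene | C/C1=C/C[C@@H]2[C@H](CC2(C)C)C(=C)CC[C@@H]1O[Si](C(C)C)(C(C)C)C(C)C | intermediate
6 | (1R,3Z,5S,9S)-5-(triisopropylsilyloxy)caryophyll-3-ene-8,13-diol (C8 configuration not defined) | C/C1=C/C[C@@H]2[C@H](CC2(C)C)C(O)(CO)CC[C@@H]1O[Si](C(C)C)(C(C)C)C(C)C | intermediate
7 | (1R,3Z,5S,9S)-5-(triisopropylsilyloxy)-13-norcaryophyll-3-en-8-one | C/C1=C/C[C@@H]2[C@H](CC2(C)C)C(=O)CC[C@@H]1O[Si](C(C)C)(C(C)C)C(C)C | intermediate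
8 | 4-methylpent-1-yne | C#CCC(C)C | starting material
9 | (4-methylpent-1-yn-1-yl)lithium | [Li]C#CCC(C)C | intermediate
10 | dichloro(4-methylpent-1-yn-1-yl)cerium | Cl[Ce](Cl)C#CCC(C)C | intermediate
11 | (1R,3Z,5S,8R,9S)-8-(4-methylpent-1-yn-1-yl)-5-(triisopropylsilyloxy)-13-norcaryophyll-3-en-8-ol (C8 tertiary propargylic alcohol; 8R epimer drawn) | C/C1=C/C[C@@H]2[C@H](CC2(C)C)[C@](O)(CC[C@@H]1O[Si](C(C)C)(C(C)C)C(C)C)C#CCC(C)C | intermediate
12 | syncarpic acid, 2,2,4,4-tetramethylcyclohexane-1,3,5-trione | CC1(C)C(=O)CC(=O)C(C)(C)C1=O | starting material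
13 | C8 propargylic cation formed from 11 by loss of water | C/C1=C/C[C@@H]2[C@H](CC2(C)C)[C+](CC[C@@H]1O[Si](C(C)C)(C(C)C)C(C)C)C#CCC(C)C | intermediate
14 | allenyl trione: C1' of the syncarpic ring bonded to C7' of the allene C8=C13=C7'(isobutyl); allene axis not defined | C/C1=C/C[C@@H]2[C@H](CC2(C)C)C(CC[C@@H]1O[Si](C(C)C)(C(C)C)C(C)C)=C=C(CC(C)C)C1C(=O)C(C)(C)C(=O)C(C)(C)C1=O | intermediate
15 | 1-oxatriene: alkylidene trione C1'=C7'(isobutyl)–C13H=C8; C13=C8 geometry not defined | C/C1=C/C[C@@H]2[C@H](CC2(C)C)C(CC[C@@H]1O[Si](C(C)C)(C(C)C)C(C)C)=CC(CC(C)C)=C1C(=O)C(C)(C)C(=O)C(C)(C)C1=O | intermediate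
16 | spiro 2H-pyran, C5 triisopropylsilyl ether (1R,3Z,5S,8R,9S; C13=C7' double bond, isobutyl on C7'; the descriptor at C8 changes to S in 18 without any change in space) | C/C1=C/C[C@@H]2[C@H](CC2(C)C)[C@]2(CC[C@@H]1O[Si](C(C)C)(C(C)C)C(C)C)C=C(CC(C)C)C1=C(O2)C(C)(C)C(=O)C(C)(C)C1=O | intermediate
17 | oxocarbenium ion formed from 16 by protonation at C13 | C/C1=C/C[C@@H]2[C@H](CC2(C)C)[C@]2(CC[C@@H]1O[Si](C(C)C)(C(C)C)C(C)C)CC(CC(C)C)=C1C(=[O+]2)C(C)(C)C(=O)C(C)(C)C1=O | intermediate
18 | O-triisopropylsilyl tomentodione P (1R,3Z,5S,8S,9S,7'S) | C/C1=C/C[C@@H]2[C@H](CC2(C)C)[C@]2(CC[C@@H]1O[Si](C(C)C)(C(C)C)C(C)C)C[C@H](CC(C)C)C1=C(O2)C(C)(C)C(=O)C(C)(C)C1=O | intermediate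
19 | tomentodione P (1R,3Z,5S,8S,9S,7'S) | C/C1=C/C[C@@H]2[C@H](CC2(C)C)[C@]2(CC[C@@H]1O)C[C@H](CC(C)C)C1=C(O2)C(C)(C)C(=O)C(C)(C)C1=O | target

**Step count**

Total steps: 9. Longest linear sequence: 9 steps, from 1 to 19.

**Steps most likely to fail**

Step 7. The C8 cation may be drained before the dione reaches it: by loss of a proton from C7 or C9 (conjugated enyne), by return of water at C7' (Meyer–Schuster enone), or by transannular capture by the C3=C4 bond. The electrocyclisation may also close on the other face of C8.

The fallback builds the same pyran by a cation-free inverse-demand hetero-Diels–Alder reaction and sets out from 5, which still carries the C8=C13 bond. Heating 5 with syncarpic acid 12, 3-methylbutanal and catalytic ethylenediammonium diacetate in toluene should form, by Knoevenagel condensation in the flask, the heterodiene 2,2,4,4-tetramethyl-6-(3-methylbutylidene)cyclohexane-1,3,5-trione F1. Its enone oxygen should add to the more substituted C8 and its alkylidene carbon to C13 of the exocyclic alkene. This comes back to the route at 18, whose C8/C7' diastereomers would be separated there.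

Step 8. The acid may ionise the allylic, tertiary spiro C8–O bond faster than hydride is transferred, leading to ring opening or reductive loss of the oxygen at C8, or hydride may reach C7' from the C9 face.

The fallback replaces the cationic reduction by a radical one, a metal-hydride hydrogen-atom-transfer hydrogenation under neutral conditions. Treating 16 with tris(2,2,6,6-tetramethylheptane-3,5-dionato)manganese, Mn(dpm)3, PhSiH3 and t-BuOOH in i-PrOH should add a hydrogen atom to C13 of the conjugated diene to give the stabilised allylic C7' radical, and the second hydrogen should be taken up from the less hindered face. The isolated C3=C4 bond forms no comparably stabilised radical and should react more slowly. This returns directly to 18 without a new compound.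

Step 1. The amide may remove a hydrogen from the C12 methyl instead of C3, giving the exocyclic alkene, or the ring may deliver the (3E) isomer.

The fallback accepts the methyl-side elimination and moves the double bond afterwards; it sets out from 1 and returns at 3:

- Lithium diethylamide in ether should give (1R,5R,9S)-caryophylla-4(12),8(13)-dien-5-ol F2 by the usual preference of lithium amides for the least substituted hydrogen.
- Dess–Martin oxidation gives the exo-methylene enone (1R,9S)-caryophylla-4(12),8(13)-dien-5-one F3.
- Conjugate reduction with LiBH(s-Bu)3 at −78 °C generates the C4 enolate regiospecifically, and trapping with PhSeCl gives (1R,9S)-4-(phenylselanyl)caryophyll-8(13)-en-5-one F4.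
- Oxidation with H2O2 and syn-elimination of the selenoxide toward C3 should give the conjugated (Z)-enone 3; any F3 regenerated by elimination toward the methyl would be recycled.

**Further compounds**

F1 | step 7 | 2,2,4,4-tetramethyl-6-(3-methylbutylidene)cyclohexane-1,3,5-trione | CC(C)CC=C1C(=O)C(C)(C)C(=O)C(C)(C)C1=O
F0 | step 8 | none | none
F2 | step 1 | (1R,5R,9S)-caryophylla-4(12),8(13)-dien-5-ol | C=C1CC[C@@H]2[C@H](CC2(C)C)C(=C)CC[C@H]1O
F3 | step 1 | (1R,9S)-caryophylla-4(12),8(13)-dien-5-one | C=C1CC[C@@H]2[C@H](CC2(C)C)C(=C)CCC1=O
F4 | step 1 | (1R,9S)-4-(phenylselanyl)caryophyll-8(13)-en-5-one (C4 epimers) | CC1([Se]c2ccccc2)CC[C@@H]2[C@H](CC2(C)C)C(=C)CCC1=O
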